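**Retrosynthetic overview**
- The target is opened first at the bond between the quaternary ring carbon and the CH2C(=O)Ar arm: a catalyst-controlled Mukaiyama addition of the silyl enol ether of protected 2′,5′-dihydroxyacetophenone to the cyclic oxocarbenium ion of a 4,7-dihydrooxepine-2-carboxylate sets the only stereocentre.
- The dihydrooxepine is opened by a formal (4+3) disconnection at O1–C7 and C3–C4: a palladium acyl carbene from a diazopyruvate ester is added to the terminal C=C of silyl-protected E-hydroxymyrcene, and the cis-alkenylcyclopropyl keto ester rearranges by a retro-Claisen (hetero-Cope) [3,3] shift.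
- Enabling feature: in the oxepine ring, C4–C5=C6(R)–C7 is the 1,4-adduct pattern of a 2-substituted buta-1,3-diene, and O1–C2–C3 is a C–C–O unit at the α-keto ester (acyl carbene) oxidation level, so the ring is the strain-release isomer of a cis-2-alkenylcyclopropyl ketone.
- Only the oxepine ring is built (one operation); the hydroquinone ring enters intact; one fluoride step removes all protecting groups.

Key step: step 5

Assumption: the descriptors of the target are read as S at the quaternary ring carbon and E at the side-chain double bond; oxepine numbering O1, C2 (quaternary), C3, C4, C5=C6, C7 is used throughout.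

**Route**

Step 1
Reactants: 1 β-myrcene (7-methyl-3-methylideneocta-1,6-diene)
Product: 2 (2E)-2-methyl-6-methylideneocta-2,7-dien-1-ol
Conditions: SeO2 (0.1 equiv), t-BuOOH (2 equiv), salicylic acid (0.1 equiv), CH2Cl2, 0 °C to 23 °C
Reagents that add atoms: tert-butyl hydroperoxide, CC(C)(C)OO (terminal oxidant; the oxygen is passed on through SeO2, O=[Se]=O)
Why: Allylic oxidation by SeO2 (ene reaction, then [2,3]-sigmatropic shift) attacks the E-methyl group of the electron-rich trisubstituted alkene and should give the E-allylic alcohol, the conjugated diene being less reactive.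

Step 2
Reactants: 2 (2E)-2-methyl-6-methylideneocta-2,7-dien-1-ol
Product: 3 tert-butyl(dimethyl){[(2E)-2-methyl-6-methylideneocta-2,7-dien-1-yl]oxy}silane
Conditions: t-BuMe2SiCl (1.2 equiv), imidazole (2 equiv), DMF, 23 °C
Reagents that add atoms: tert-butyl(chloro)dimethylsilane, CC(C)(C)[Si](C)(C)Cl
Why: Standard silylation of a primary alcohol; it removes the O–H bond that would otherwise trap the carbene of step 5.

Step 3
Reactants: 4 2-(trimethylsilyl)ethanol; 5 oxalyl chloride
Product: 6 2-(trimethylsilyl)ethyl chloro(oxo)acetate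
Conditions: 5 (3 equiv), Et2O, 0 °C to 23 °C; volatiles removed under vacuum
Reagents that add atoms: none
Why: Acylation of the alcohol by excess oxalyl chloride should stop at the mono-ester, because the chloro(oxo)acetate is less electrophilic than oxalyl chloride.

Step 4
Reactants: 6 2-(trimethylsilyl)ethyl chloro(oxo)acetate
Product: 7 2-(trimethylsilyl)ethyl 3-diazo-2-oxopropanoate
Conditions: Me3SiCHN2 (2.2 equiv), MeCN–THF, 0 °C to 23 °C
Reagents that add atoms: (trimethylsilyl)diazomethane, C[Si](C)(C)C=[N+]=[N-]
Why: C-acylation of the diazoalkane by the acid chloride with loss of Me3SiCl (diazo ketone synthesis of the Arndt–Eistert type) should give the diazopyruvate, the acyl chloride reacting far faster than the ester.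

Step 5
Reactants: 3 tert-butyl(dimethyl){[(2E)-2-methyl-6-methylideneocta-2,7-dien-1-yl]oxy}silane; 7 2-(trimethylsilyl)ethyl 3-diazo-2-oxopropanoate
Product: 9 2-(trimethylsilyl)ethyl 6-[(3E)-5-{[tert-butyl(dimethyl)silyl]oxy}-4-methylpent-3-en-1-yl]-4,7-dihydrooxepine-2-carboxylate, via cis-cyclopropyl keto ester 8 (not isolated)
Conditions: 3 (2 equiv), Pd2(dba)3 (2.5 mol %), toluene, 40 °C, 7 added over 6 h; then 60 °C, 12 h
Reagents that add atoms: none
Why: Zerovalent palladium decomposes 7 to a palladium acyl carbene, which is transferred to the monosubstituted C=C of 3 ([2+1] closure of the cyclopropane, making the C3–C4 bond); palladium carbenes are known to prefer the terminal, less substituted double bond of 2-substituted 1,3-dienes, the reverse of electrophilic rhodium carbenoids, so the 1,1-disubstituted and trisubstituted alkenes should stay untouched. In cis-8 the keto carbonyl and the alkenyl group lie on one face, so a concerted [3,3] sigmatropic shift (retro-Claisen rearrangement, boat transition state) forms the O1–C7 bond, breaks the cyclopropane bond C3–C5 and thereby closes the seven-membered ring. The closest known reactions are the retro-Claisen rearrangement of cis-2-vinylcyclopropyl aldehydes and ketones to 2,5-dihydrooxepines and the cyclopropanation/Cope (4+3) annulation of vinyl carbenoids with dienes. The shift should be driven by release of cyclopropane strain, by exchange of a destabilised 1,2-dicarbonyl for a conjugated 2-alkoxyacrylate and by the gain of an endocyclic trisubstituted alkene. No stereocentre survives (C2 is still sp2) and the ring fixes the C5=C6 bond as Z. The step needs site selectivity among three alkenes, secured by the vinyl group being the only unhindered terminal alkene that palladium binds, and a cis cyclopropane; no control of the cis/trans ratio is expected, and the trans isomer cannot rearrange (see fallback).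

Step 6
Reactants: 10 1-(2,5-dihydroxyphenyl)ethanone
Product: 11 tert-butyl[(1-{2,5-bis[(tert-butyldimethylsilyl)oxy]phenyl}ethenyl)oxy]dimethylsilane
Conditions: t-BuMe2SiOTf (3.5 equiv), Et3N (5 equiv), CH2Cl2, 0 °C to 23 °C
Reagents that add atoms: tert-butyldimethylsilyl trifluoromethanesulfonate, CC(C)(C)[Si](C)(C)OS(=O)(=O)C(F)(F)F
Why: The silyl triflate with amine base silylates both phenols and converts the methyl ketone into its silyl enol ether (soft enolisation), the methyl group being the only enolisable position.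

Step 7
Reactants: 9 2-(trimethylsilyl)ethyl 6-[(3E)-5-{[tert-butyl(dimethyl)silyl]oxy}-4-methylpent-3-en-1-yl]-4,7-dihydrooxepine-2-carboxylate; 11 tert-butyl[(1-{2,5-bis[(tert-butyldimethylsilyl)oxy]phenyl}ethenyl)oxy]dimethylsilane
Product: 13 2-(trimethylsilyl)ethyl (2S)-2-(2-{2,5-bis[(tert-butyldimethylsilyl)oxy]phenyl}-2-oxoethyl)-6-[(3E)-5-{[tert-butyl(dimethyl)silyl]oxy}-4-methylpent-3-en-1-yl]-2,3,4,7-tetrahydrooxepine-2-carboxylate, via methyl ketal 12 (not isolated)
Conditions: MeOH (1.05 equiv), one enantiomer of a confined chiral imidodiphosphorimidate (IDPi) Brønsted acid (5 mol %, enantiomer chosen by a small screen for the S product), toluene, −20 °C; then 11 (1.6 equiv), −60 °C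
Reagents that add atoms: none
Why: Proposed new method: the strong chiral acid adds methanol across the 2-alkoxyacrylate C2=C3 bond (proton to C3) to give ketal 12; the silylated catalyst formed from 11 then ionises 12, with loss of MeOSi(t-Bu)Me2, to a cyclic C2 oxocarbenium ion paired with the confined chiral anion, and Mukaiyama addition of 11 to the open face of this ion should set the quaternary S centre under catalyst control; the closest known reaction type is the imidodiphosphorimidate-catalysed asymmetric addition of enol silanes to cyclic oxocarbenium ions made from lactol acetates, here extended to a fully substituted, ester-bearing ion.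

Step 8
Reactants: 13 2-(trimethylsilyl)ethyl (2S)-2-(2-{2,5-bis[(tert-butyldimethylsilyl)oxy]phenyl}-2-oxoethyl)-6-[(3E)-5-{[tert-butyl(dimethyl)silyl]oxy}-4-methylpent-3-en-1-yl]-2,3,4,7-tetrahydrooxepine-2-carboxylate
Product: 14 (2S)-2-[2-(2,5-dihydroxyphenyl)-2-oxoethyl]-6-[(3E)-5-hydroxy-4-methylpent-3-en-1-yl]-2,3,4,7-tetrahydrooxepine-2-carboxylic acid
Conditions: Bu4NF (6 equiv), THF, 0 °C to 23 °C, under argon; aq. NH4Cl work-up
Reagents that add atoms: none
Why: Fluoride cleaves the three Si–O bonds and triggers β-fragmentation of the 2-(trimethylsilyl)ethyl ester (loss of ethene and Me3SiF), so one mild operation should free both phenols, the allylic alcohol and the acid; the stereocentre carries no hydrogen and cannot epimerise.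

**Compound list**
1 | β-myrcene (7-methyl-3-methylideneocta-1,6-diene) | CC(C)=CCCC(=C)C=C | starting material
2 | (2E)-2-methyl-6-methylideneocta-2,7-dien-1-ol | C/C(=C\CCC(=C)C=C)CO | intermediate
3 | tert-butyl(dimethyl){[(2E)-2-methyl-6-methylideneocta-2,7-dien-1-yl]oxy}silane | C/C(=C\CCC(=C)C=C)CO[Si](C)(C)C(C)(C)C | intermediate
4 | 2-(trimethylsilyl)ethanol | C[Si](C)(C)CCO | starting material
5 | oxalyl chloride | O=C(Cl)C(=O)Cl | starting material
6 | 2-(trimethylsilyl)ethyl chloro(oxo)acetate | C[Si](C)(C)CCOC(=O)C(=O)Cl | intermediate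
7 | 2-(trimethylsilyl)ethyl 3-diazo-2-oxopropanoate | C[Si](C)(C)CCOC(=O)C(=O)C=[N+]=[N-] | intermediate
8 | 2-(trimethylsilyl)ethyl 2-{cis-2-[(5E)-7-{[tert-butyl(dimethyl)silyl]oxy}-6-methylhepta-1,5-dien-2-yl]cyclopropyl}-2-oxoacetate (racemic, one enantiomer drawn) | C[Si](C)(C)CCOC(=O)C(=O)[C@H]1C[C@H]1C(=C)CC/C=C(\C)CO[Si](C)(C)C(C)(C)C | intermediate (not isolated)
9 | 2-(trimethylsilyl)ethyl 6-[(3E)-5-{[tert-butyl(dimethyl)silyl]oxy}-4-methylpent-3-en-1-yl]-4,7-dihydrooxepine-2-carboxylate | C[Si](C)(C)CCOC(=O)C1=CCC=C(CC/C=C(\C)CO[Si](C)(C)C(C)(C)C)CO1 | intermediate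
10 | 1-(2,5-dihydroxyphenyl)ethanone | CC(=O)c1cc(O)ccc1O | starting material
11 | tert-butyl[(1-{2,5-bis[(tert-butyldimethylsilyl)oxy]phenyl}ethenyl)oxy]dimethylsilane | C=C(O[Si](C)(C)C(C)(C)C)c1cc(O[Si](C)(C)C(C)(C)C)ccc1O[Si](C)(C)C(C)(C)C | intermediate
12 | 2-(trimethylsilyl)ethyl 6-[(3E)-5-{[tert-butyl(dimethyl)silyl]oxy}-4-methylpent-3-en-1-yl]-2-methoxy-2,3,4,7-tetrahydrooxepine-2-carboxylate (racemic) | COC1(C(=O)OCC[Si](C)(C)C)CCC=C(CC/C=C(\C)CO[Si](C)(C)C(C)(C)C)CO1 | intermediate (not isolated)
13 | 2-(trimethylsilyl)ethyl (2S)-2-(2-{2,5-bis[(tert-butyldimethylsilyl)oxy]phenyl}-2-oxoethyl)-6-[(3E)-5-{[tert-butyl(dimethyl)silyl]oxy}-4-methylpent-3-en-1-yl]-2,3,4,7-tetrahydrooxepine-2-carboxylate | C/C(=C\CCC1=CCC[C@](CC(=O)c2cc(O[Si](C)(C)C(C)(C)C)ccc2O[Si](C)(C)C(C)(C)C)(C(=O)OCC[Si](C)(C)C)OC1)CO[Si](C)(C)C(C)(C)C | intermediate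
14 | (2S)-2-[2-(2,5-dihydroxyphenyl)-2-oxoethyl]-6-[(3E)-5-hydroxy-4-methylpent-3-en-1-yl]-2,3,4,7-tetrahydrooxepine-2-carboxylic acid | C/C(=C\CCC1=CCC[C@](CC(=O)c2cc(O)ccc2O)(C(=O)O)OC1)CO | target

**Step count and risks**

Total step count: 8. Longest linear sequence: 5 steps (steps 1, 2, 5, 7, 8).

Step 7 (proposed new method). What may go wrong: poor facial discrimination in the addition to the ester-substituted oxocarbenium ion, or loss of the ion by elimination back to 9. The fallback sets out from 9 and comes back to the route at 14. Methanol and pyridinium p-toluenesulfonate convert 9 into ketal 12, now isolated. Me3SiOTf (0.1 equiv) and 11 in CH2Cl2 at −78 °C give the racemic adduct F1 (Mukaiyama addition to a ketal). Bu4NF gives the racemic acid F2. Fractional crystallisation with 1-phenylethylamine gives the salt of the S acid F3 (the amine enantiomer is chosen by which salt crystallises), and partition between aqueous HCl and ethyl acetate liberates 14.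

Step 5 (key step). What may go wrong: carbene transfer delivers largely the trans cyclopropane, which cannot enter the sigmatropic shift and accumulates. The fallback sets out from 3 and 7 and comes back at 9. The carbene transfer is run at 25 °C and the trans cyclopropyl keto ester F4 is separated from 9. LiN(SiMe3)2 (THF, −78 °C) converts F4 into the planar lithium enolate F5. Protonation at −78 °C with 2,6-di-tert-butylphenol, from the face remote from the alkenyl group, should return the cis isomer 8, which rearranges to 9 on warming to 60 °C.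

Step 1. What may go wrong: over-oxidation to the enal and competing oxidation at the diene erode the material supply. The fallback sets out from 1 and comes back at 2. m-Chloroperbenzoic acid (CH2Cl2, NaHCO3, 0 °C) epoxidises only the trisubstituted alkene to give the epoxide F6. Al(Oi-Pr)3 in toluene at 110 °C isomerises it to the secondary allylic alcohol F7. Ph3SiOReO3 (2 mol %, Et2O, 0 °C) then effects 1,3-transposition of the hydroxyl group to the thermodynamically preferred primary E-allylic alcohol 2.

Further compounds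
F1 | step 7 | racemic 2-(trimethylsilyl)ethyl 2-(2-{2,5-bis[(tert-butyldimethylsilyl)oxy]phenyl}-2-oxoethyl)-6-[(3E)-5-{[tert-butyl(dimethyl)silyl]oxy}-4-methylpent-3-en-1-yl]-2,3,4,7-tetrahydrooxepine-2-carboxylate | C/C(=C\CCC1=CCCC(CC(=O)c2cc(O[Si](C)(C)C(C)(C)C)ccc2O[Si](C)(C)C(C)(C)C)(C(=O)OCC[Si](C)(C)C)OC1)CO[Si](C)(C)C(C)(C)C
F2 | step 7 | racemic 2-[2-(2,5-dihydroxyphenyl)-2-oxoethyl]-6-[(3E)-5-hydroxy-4-methylpent-3-en-1-yl]-2,3,4,7-tetrahydrooxepine-2-carboxylic acid | C/C(=C\CCC1=CCCC(CC(=O)c2cc(O)ccc2O)(C(=O)O)OC1)CO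
F3 | step 7 | 1-phenylethylammonium (2S)-2-[2-(2,5-dihydroxyphenyl)-2-oxoethyl]-6-[(3E)-5-hydroxy-4-methylpent-3-en-1-yl]-2,3,4,7-tetrahydrooxepine-2-carboxylate (one enantiomer of the amine, drawn without its configuration) | C/C(=C\CCC1=CCC[C@](CC(=O)c2cc(O)ccc2O)(C(=O)[O-])OC1)CO.CC([NH3+])c1ccccc1
F4 | step 5 | 2-(trimethylsilyl)ethyl 2-{trans-2-[(5E)-7-{[tert-butyl(dimethyl)silyl]oxy}-6-methylhepta-1,5-dien-2-yl]cyclopropyl}-2-oxoacetate (racemic, one enantiomer drawn) | C[Si](C)(C)CCOC(=O)C(=O)[C@H]1C[C@@H]1C(=C)CC/C=C(\C)CO[Si](C)(C)C(C)(C)C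
F5 | step 5 | lithium enolate of F4 (lithium 1-{2-[(5E)-7-{[tert-butyl(dimethyl)silyl]oxy}-6-methylhepta-1,5-dien-2-yl]cyclopropylidene}-2-oxo-2-[2-(trimethylsilyl)ethoxy]ethanolate) | [Li+].[O-]C(C(=O)OCC[Si](C)(C)C)=C1CC1C(=C)CC/C=C(\C)CO[Si](C)(C)C(C)(C)C
F6 | step 1 | 2,2-dimethyl-3-(3-methylidenepent-4-en-1-yl)oxirane (racemic) | CC1(C)OC1CCC(=C)C=C
F7 | step 1 | 2-methyl-6-methylideneocta-1,7-dien-3-ol (racemic) | C=CC(=C)CCC(O)C(C)=C
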